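Locants: tetralin C1 (isopropyl), C4 (methyl), C5/C6 (OH), C7 (CHO), C8 (pyranonyl); ring A is the arene. The route rests on cutting ring A at C8–C8a: its four contiguous, fully substituted carbons C5–C8 come from a squarate ring that already carries the C5 and C6 oxygens, and C4a=C8a from a carvone-derived cyclohexenyllithium holding both stereocentres. The precursor is a 4-cyclohexenyl-4-methoxy-3-isopropoxy-2-isobutenylcyclobutenone. Heating opens it to a dienylketene whose carbon C8 closes onto C8a, giving in one operation the hexasubstituted arene with O5 and O6 masked, C7 bearing a latent formyl group and only the C8 hydroxyl free for triflation and pyranone attachment.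

Key step: step 5

Assumption: the target structure defines no configuration for the hindered C8–C3' axis, so none is controlled; the pyranone (O1', C2'–C6') is handled as its 4-hydroxy-2-pyranone tautomer.

Step 1
Reactants: 1 (S)-(+)-carvone
Product: 2 trans-carvomenthone [(2S,5S)-2-methyl-5-(propan-2-yl)cyclohexan-1-one]
Conditions: H2 (1 atm), 10% Pd/C, EtOAc, rt; then NaOMe (cat.), MeOH, rt
Reagents that add atoms: none
Why: Heterogeneous hydrogenation saturates both C=C bonds without touching the carvone-derived centre (later C1), and the new methyl-bearing centre (later C4) is set under thermodynamic control by base epimerisation next to the ketone, which should favour the trans, diequatorial isomer.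

Step 2
Reactants: 2 trans-carvomenthone; 3 2,4,6-tri(propan-2-yl)benzenesulfonohydrazide
Product: 4 (E)-trisylhydrazone of 2 [N'-[(1E,2S,5S)-2-methyl-5-(propan-2-yl)cyclohexylidene]-2,4,6-tri(propan-2-yl)benzenesulfonohydrazide]
Conditions: MeOH, HCl (cat.), rt; recrystallisation
Reagents that add atoms: none
Why: Acid-catalysed hydrazone formation places the sulfonamide nitrogen anti to the more substituted α-carbon, the methyl centre stays in its preferred equatorial configuration, and recrystallisation should remove the minor cis epimer carried over from step 1.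

Step 3
Reactants: 5 diisopropyl squarate; 6 2-methylprop-1-en-1-ylmagnesium bromide
Product: 8 3-(2-methylprop-1-en-1-yl)-4-(propan-2-yloxy)cyclobut-3-ene-1,2-dione, via squarate mono-adduct 7 (not isolated)
Conditions: THF, −78 °C; then 6 M HCl, 0 °C → rt
Reagents that add atoms: water, O
Why: 1,2-Addition of the alkenyl Grignard reagent to one squarate carbonyl followed by acid-promoted allylic transposition and loss of isopropanol is the standard entry to 3-alkoxy-4-substituted cyclobutenediones.

Step 4
Reactants: 4 (E)-trisylhydrazone; 8 3-(2-methylprop-1-en-1-yl)-4-(propan-2-yloxy)cyclobut-3-ene-1,2-dione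
Product: 11 4-methoxy-4-[(3R,6S)-6-methyl-3-(propan-2-yl)cyclohex-1-en-1-yl]-2-(2-methylprop-1-en-1-yl)-3-(propan-2-yloxy)cyclobut-2-en-1-one (both epimers at the ring carbon), via vinyllithium 9 (not isolated), via lithium alkoxide 10 (not isolated)
Conditions: s-BuLi (2.05 equiv), THF, −78 → 0 °C; added to 8, THF, −78 °C; MeOTf (3 equiv), −78 → 0 °C
Reagents that add atoms: methyl trifluoromethanesulfonate, COS(=O)(=O)C(F)(F)F
Why: Shapiro reaction (dianion formation at the less substituted α-CH2, loss of sulfinate and N2) gives the vinyllithium with the future C4a=C8a bond in place, which adds 1,2 to the ketone-like carbonyl of 8 beside the isopropoxy-bearing carbon because the other carbonyl is deactivated as a vinylogous ester, and the tertiary alkoxide is then O-methylated; the new quaternary centre forms without control, which is immaterial because it becomes sp2 in step 5.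

Step 5
Reactants: 11 4-cyclohexenyl-4-methoxycyclobutenone
Product: 14 (1R,4S)-5-methoxy-4-methyl-7-(2-methylprop-1-en-1-yl)-6-(propan-2-yloxy)-1-(propan-2-yl)-1,2,3,4-tetrahydronaphthalen-8-ol, via dienylketene 12 (not isolated), via cyclohexadienone 13 (not isolated)
Conditions: p-xylene (degassed), 140 °C, argon
Reagents that add atoms: none
Why: Heating triggers conrotatory four-electron electrocyclic opening of the cyclobutenone across the C5–C8 bond to dienylketene 12, which undergoes thermal disrotatory six-electron electrocyclisation between the ketene carbon C8 and the alkene terminus C8a to give cyclohexa-2,4-dienone 13, and enolisation with loss of the C8a hydrogen aromatises ring A to phenol 14. The closest known reaction type is the Moore ring expansion of 4-alkenyl-4-alkoxycyclobutenones to mono-protected hydroquinones. Ring A, a six-membered carbocycle, is closed by pericyclic C8–C8a bond formation of a Z-dienylketene. No lasting stereocentre is created, since C8a is sp3 only in 13, and C1 and C4 are bystanders under neutral thermal conditions. The selectivity required is torquoselectivity, secured by the methoxy donor on the breaking sp3 carbon, which rotates outward and so turns the cyclohexenyl group inward beside the ketene; the cross-conjugated isobutenyl group cannot enter the triene. The substitution pattern (oxygen on C5 and C6, carbon on C7, free hydroxyl only on C8) was already fixed by the site-selective addition in step 4.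

Step 6
Reactants: 14 tetralin-8-ol
Product: 15 (1R,4S)-5-methoxy-4-methyl-7-(2-methylprop-1-en-1-yl)-6-(propan-2-yloxy)-1-(propan-2-yl)-1,2,3,4-tetrahydronaphthalen-8-yl trifluoromethanesulfonate
Conditions: Tf2O, pyridine, CH2Cl2, 0 °C
Reagents that add atoms: trifluoromethanesulfonic anhydride, O=S(=O)(OS(=O)(=O)C(F)(F)F)C(F)(F)F
Why: O-Sulfonylation of the only free hydroxyl with a small, highly reactive electrophile should proceed despite the flanking groups and activates C8 for cross-coupling.

Step 7
Reactants: 15 aryl triflate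
Product: 16 (1R,4S)-7-formyl-5-methoxy-4-methyl-6-(propan-2-yloxy)-1-(propan-2-yl)-1,2,3,4-tetrahydronaphthalen-8-yl trifluoromethanesulfonate
Conditions: O3, CH2Cl2/MeOH, NaHCO3, −78 °C; then Me2S, −78 °C → rt
Reagents that add atoms: ozone, [O-][O+]=O
Why: Ozonolysis with reductive work-up cleaves the electron-rich trisubstituted alkene, the only alkene present at this stage, far faster than ozone attacks the triflate-bearing arene.

Step 8
Reactants: 16 formyl aryl triflate
Product: 17 (1R,4S)-7-(1,3-dioxolan-2-yl)-5-methoxy-4-methyl-6-(propan-2-yloxy)-1-(propan-2-yl)-1,2,3,4-tetrahydronaphthalen-8-yl trifluoromethanesulfonate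
Conditions: HOCH2CH2OH, TsOH·H2O (cat.), benzene, reflux (Dean–Stark)
Reagents that add atoms: ethylene glycol, OCCO
Why: Acid-catalysed acetalisation with azeotropic water removal leaves aryl ethers and triflate untouched and shields the formyl group from the enolates of steps 9, 10 and 12.

Step 9
Reactants: 17 dioxolane aryl triflate; 18 (2-tert-butoxy-2-oxoethyl)zinc bromide
Product: 19 tert-butyl 2-[(1R,4S)-7-(1,3-dioxolan-2-yl)-5-methoxy-4-methyl-6-(propan-2-yloxy)-1-(propan-2-yl)-1,2,3,4-tetrahydronaphthalen-8-yl]acetate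
Conditions: 18 (2.5 equiv), Pd2(dba)3 (5 mol %), XPhos (12 mol %), THF, 65 °C
Reagents that add atoms: none
Why: Negishi-type cross-coupling of an aryl triflate with a Reformatsky reagent is known, a bulky electron-rich biarylphosphine on zerovalent palladium should support oxidative addition and reductive elimination at the doubly ortho-substituted C8, and the mild zinc enolate tolerates acetal and ethers.

Step 10
Reactants: 19 tert-butyl arylacetate; 20 N-methoxy-N-methylacetamide
Product: 21 tert-butyl 2-[(1R,4S)-7-(1,3-dioxolan-2-yl)-5-methoxy-4-methyl-6-(propan-2-yloxy)-1-(propan-2-yl)-1,2,3,4-tetrahydronaphthalen-8-yl]-3-oxobutanoate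
Conditions: LiN(iPr)2 (1.1 equiv), THF, −78 °C; 20 (1.5 equiv), −78 → 0 °C; aq. NH4Cl
Reagents that add atoms: none
Why: Crossed Claisen-type C-acylation of the benzylic lithium ester enolate with a Weinreb amide stops at the chelated tetrahedral adduct, so over-acylation and proton exchange are avoided; the new α-centre is enolisable and disappears in step 12.

Step 11
Reactants: 22 (E)-3-(3,4-dimethoxyphenyl)prop-2-enoic acid
Product: 24 (E)-3-(3,4-dimethoxyphenyl)-N-methoxy-N-methylprop-2-enamide, via acyl imidazole 23 (not isolated)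
Conditions: 1,1'-carbonyldiimidazole, CH2Cl2, rt; then MeNH(OMe)·HCl, rt
Reagents that add atoms: N,O-dimethylhydroxylamine hydrochloride, CNOC.Cl
Why: Activation of the acid as its acyl imidazole and aminolysis is a routine Weinreb amide synthesis that leaves the E alkene unchanged.

Step 12
Reactants: 21 α-aryl β-keto ester; 24 cinnamoyl Weinreb amide
Product: 26 3-[(1R,4S)-7-(1,3-dioxolan-2-yl)-5-methoxy-4-methyl-6-(propan-2-yloxy)-1-(propan-2-yl)-1,2,3,4-tetrahydronaphthalen-8-yl]-6-[(E)-2-(3,4-dimethoxyphenyl)ethenyl]-4-hydroxy-2H-pyran-2-one, via triketo ester 25 (not isolated)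
Conditions: LiN(iPr)2 (2.2 equiv), THF, −78 → 0 °C; 24 (1.2 equiv), −78 → 0 °C; aq. NH4Cl; then toluene, 110 °C
Reagents that add atoms: none
Why: The α,γ-dianion of the β-keto ester is acylated at its terminal carbon by the Weinreb amide in a 1,2 sense, and the resulting 3,5-dioxo tert-butyl ester should lactonise on heating with loss of tert-butanol, the established triketide-to-4-hydroxy-2-pyranone cyclisation.

Step 13
Reactants: 26 protected pyranone
Product: 27 heimiomycin B
Conditions: BBr3 (10 equiv), CH2Cl2, −78 °C → rt, argon; then H2O, 0 °C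
Reagents that add atoms: water, O
Why: Lewis-acid ether cleavage with BBr3 should remove the three methyl ethers and the isopropyl ether and open the dioxolane, aqueous work-up hydrolyses the borates and releases the aldehyde, and the lactone, the E alkene and both stereocentres are not addressed by the reagent.

Compound list
1 | (S)-(+)-carvone | CC1=CC[C@@H](CC1=O)C(C)=C | starting material
2 | trans-carvomenthone [(2S,5S)-2-methyl-5-(propan-2-yl)cyclohexan-1-one] | CC(C)[C@H]1CC[C@H](C)C(=O)C1 | intermediate
3 | 2,4,6-tri(propan-2-yl)benzenesulfonohydrazide | CC(C)c1cc(C(C)C)c(S(=O)(=O)NN)c(C(C)C)c1 | starting material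
4 | (E)-trisylhydrazone of 2 | CC(C)[C@H]1CC[C@H](C)/C(=N/NS(=O)(=O)c2c(C(C)C)cc(C(C)C)cc2C(C)C)C1 | intermediate
5 | diisopropyl squarate | CC(C)OC1=C(OC(C)C)C(=O)C1=O | starting material
6 | 2-methylprop-1-en-1-ylmagnesium bromide | CC(C)=C[Mg]Br | starting material
7 | 4-hydroxy-4-(2-methylprop-1-en-1-yl)-2,3-di(propan-2-yloxy)cyclobut-2-en-1-one (racemic; present as its bromomagnesium alkoxide) | CC(C)OC1=C(OC(C)C)C(O)(C=C(C)C)C1=O | intermediate
8 | 3-(2-methylprop-1-en-1-yl)-4-(propan-2-yloxy)cyclobut-3-ene-1,2-dione | CC(C)OC1=C(C=C(C)C)C(=O)C1=O | intermediate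
9 | [(3R,6S)-6-methyl-3-(propan-2-yl)cyclohex-1-en-1-yl]lithium | CC(C)[C@H]1CC[C@H](C)C(=C1)[Li] | intermediate
10 | lithium alkoxide of the 4-cyclohexenyl-4-hydroxycyclobutenone (both epimers at the carbinol carbon) | CC(C)[C@H]1CC[C@H](C)C(=C1)C1(O[Li])C(OC(C)C)=C(C=C(C)C)C1=O | intermediate
11 | 4-methoxy-4-[(3R,6S)-6-methyl-3-(propan-2-yl)cyclohex-1-en-1-yl]-2-(2-methylprop-1-en-1-yl)-3-(propan-2-yloxy)cyclobut-2-en-1-one (both epimers at the ring carbon) | CC(C)[C@H]1CC[C@H](C)C(=C1)C1(OC)C(OC(C)C)=C(C=C(C)C)C1=O | intermediate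
12 | (3Z)-4-methoxy-4-[(3R,6S)-6-methyl-3-(propan-2-yl)cyclohex-1-en-1-yl]-2-(2-methylprop-1-en-1-yl)-3-(propan-2-yloxy)buta-1,3-dien-1-one (dienylketene) | CC(C)[C@H]1CC[C@H](C)C(=C1)/C(OC)=C(OC(C)C)\C(C=C(C)C)=C=O | intermediate
13 | (1R,4S)-5-methoxy-4-methyl-7-(2-methylprop-1-en-1-yl)-6-(propan-2-yloxy)-1-(propan-2-yl)-2,3,4,8a-tetrahydronaphthalen-8(1H)-one (either C8a epimer) | CC(C)[C@H]1CC[C@H](C)C2=C(OC)C(OC(C)C)=C(C=C(C)C)C(=O)C21 | intermediate
14 | (1R,4S)-5-methoxy-4-methyl-7-(2-methylprop-1-en-1-yl)-6-(propan-2-yloxy)-1-(propan-2-yl)-1,2,3,4-tetrahydronaphthalen-8-ol | CC(C)[C@H]1CC[C@H](C)c2c(OC)c(OC(C)C)c(C=C(C)C)c(O)c21 | intermediate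
15 | 8-trifluoromethanesulfonate of 14 | CC(C)[C@H]1CC[C@H](C)c2c(OC)c(OC(C)C)c(C=C(C)C)c(OS(=O)(=O)C(F)(F)F)c21 | intermediate
16 | (1R,4S)-7-formyl-5-methoxy-4-methyl-6-(propan-2-yloxy)-1-(propan-2-yl)-1,2,3,4-tetrahydronaphthalen-8-yl trifluoromethanesulfonate | CC(C)[C@H]1CC[C@H](C)c2c(OC)c(OC(C)C)c(C=O)c(OS(=O)(=O)C(F)(F)F)c21 | intermediate
17 | (1R,4S)-7-(1,3-dioxolan-2-yl)-5-methoxy-4-methyl-6-(propan-2-yloxy)-1-(propan-2-yl)-1,2,3,4-tetrahydronaphthalen-8-yl trifluoromethanesulfonate | CC(C)[C@H]1CC[C@H](C)c2c(OC)c(OC(C)C)c(C3OCCO3)c(OS(=O)(=O)C(F)(F)F)c21 | intermediate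
18 | (2-tert-butoxy-2-oxoethyl)zinc bromide | CC(C)(C)OC(=O)C[Zn]Br | starting material
19 | tert-butyl 2-[(1R,4S)-7-(1,3-dioxolan-2-yl)-5-methoxy-4-methyl-6-(propan-2-yloxy)-1-(propan-2-yl)-1,2,3,4-tetrahydronaphthalen-8-yl]acetate | CC(C)[C@H]1CC[C@H](C)c2c(OC)c(OC(C)C)c(C3OCCO3)c(CC(=O)OC(C)(C)C)c21 | intermediate
20 | N-methoxy-N-methylacetamide | CC(=O)N(C)OC | starting material
21 | tert-butyl 2-aryl-3-oxobutanoate (aryl as in 19; α-centre unassigned) | CC(C)[C@H]1CC[C@H](C)c2c(OC)c(OC(C)C)c(C3OCCO3)c(C(C(C)=O)C(=O)OC(C)(C)C)c21 | intermediate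
22 | (E)-3-(3,4-dimethoxyphenyl)prop-2-enoic acid | COc1ccc(/C=C/C(=O)O)cc1OC | starting material
23 | (E)-3-(3,4-dimethoxyphenyl)-1-(1H-imidazol-1-yl)prop-2-en-1-one | COc1ccc(/C=C/C(=O)n2ccnc2)cc1OC | intermediate
24 | (E)-3-(3,4-dimethoxyphenyl)-N-methoxy-N-methylprop-2-enamide | COc1ccc(/C=C/C(=O)N(C)OC)cc1OC | intermediate
25 | tert-butyl (E)-2-aryl-7-(3,4-dimethoxyphenyl)-3,5-dioxohept-6-enoate (aryl as in 19; α-centre unassigned) | CC(C)[C@H]1CC[C@H](C)c2c(OC)c(OC(C)C)c(C3OCCO3)c(C(C(=O)CC(=O)/C=C/c3ccc(OC)c(OC)c3)C(=O)OC(C)(C)C)c21 | intermediate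
26 | 3-aryl-6-[(E)-2-(3,4-dimethoxyphenyl)ethenyl]-4-hydroxy-2H-pyran-2-one (aryl as in 19) | CC(C)[C@H]1CC[C@H](C)c2c(OC)c(OC(C)C)c(C3OCCO3)c(-c3c(O)cc(/C=C/c4ccc(OC)c(OC)c4)oc3=O)c21 | intermediate
27 | heimiomycin B | CC(C)[C@H]1CC[C@H](C)c2c(O)c(O)c(C=O)c(-c3c(O)cc(/C=C/c4ccc(O)c(O)c4)oc3=O)c21 | target

Total step count: 13. Longest linear sequence: 11 steps (steps 1, 2, 4, 5, 6, 7, 8, 9, 10, 12, 13); steps 3 and 11 are convergent side steps.

Steps most likely to fail

Step 9. Transmetalation and reductive elimination at C8, which is flanked by the dioxolane-bearing C7 and by C8a with its neighbouring isopropyl-bearing C1, may be so slow that reduction or hydrolysis of the triflate takes over. The fallback sets out from 17 and replaces the enolate coupling by a vinyl coupling with later oxidation-state adjustment. Suzuki–Miyaura coupling of 17 with potassium vinyltrifluoroborate (PdCl2(dppf), Cs2CO3, THF/H2O, 80 °C) would give the 8-vinyl arene F1. Hydroboration–oxidation (9-BBN, THF; then NaOH, H2O2) would give the 2-arylethanol F2. Buffered oxidation (TEMPO cat., NaOCl cat., NaClO2, MeCN/phosphate buffer) would give the arylacetic acid F3. Esterification (Boc2O, DMAP, t-BuOH) returns to the route at 19.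

Step 10. C-Acylation of the congested benzylic enolate by the amide electrophile may be sluggish, so that 19 is returned or the enolate decomposes on warming. The fallback sets out from 19 and uses a small aldehyde electrophile followed by oxidation. Aldol addition of the lithium enolate (LiN(iPr)2, THF, −78 °C) to acetaldehyde would give the β-hydroxy ester F4 as a diastereomer mixture, and Dess–Martin periodinane oxidation (CH2Cl2, NaHCO3, rt) comes back to the route at 21.

Step 4. The one-pot sequence may suffer from incomplete fragmentation or premature protonation of the vinyllithium, and from competition between lithium sulfinate and the hindered tertiary alkoxide for the methylating agent. The fallback sets out from 4 and separates the three events. The Shapiro vinyllithium is quenched with iodine to give the vinyl iodide F5, which is purified. Iodine–lithium exchange (t-BuLi, 2 equiv, Et2O, −78 °C) regenerates 9 free of by-products; addition to 8 and an NH4Cl quench give the tertiary alcohol F6, which is isolated. Neutral O-methylation (MeI, Ag2O, K2CO3, MeCN, rt) returns to the route at 11.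

Further compounds
F1 | step 9 | (1R,4S)-7-(1,3-dioxolan-2-yl)-8-ethenyl-5-methoxy-4-methyl-6-(propan-2-yloxy)-1-(propan-2-yl)-1,2,3,4-tetrahydronaphthalene | CC(C)[C@H]1CC[C@H](C)c2c(OC)c(OC(C)C)c(C3OCCO3)c(C=C)c21
F2 | step 9 | 2-[(1R,4S)-7-(1,3-dioxolan-2-yl)-5-methoxy-4-methyl-6-(propan-2-yloxy)-1-(propan-2-yl)-1,2,3,4-tetrahydronaphthalen-8-yl]ethan-1-ol | CC(C)[C@H]1CC[C@H](C)c2c(OC)c(OC(C)C)c(C3OCCO3)c(CCO)c21
F3 | step 9 | 2-[(1R,4S)-7-(1,3-dioxolan-2-yl)-5-methoxy-4-methyl-6-(propan-2-yloxy)-1-(propan-2-yl)-1,2,3,4-tetrahydronaphthalen-8-yl]acetic acid | CC(C)[C@H]1CC[C@H](C)c2c(OC)c(OC(C)C)c(C3OCCO3)c(CC(=O)O)c21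
F4 | step 10 | tert-butyl 2-aryl-3-hydroxybutanoate (aryl as in 19; diastereomer mixture) | CC(C)[C@H]1CC[C@H](C)c2c(OC)c(OC(C)C)c(C3OCCO3)c(C(C(C)O)C(=O)OC(C)(C)C)c21
F5 | step 4 | (3R,6S)-1-iodo-6-methyl-3-(propan-2-yl)cyclohex-1-ene | CC(C)[C@H]1CC[C@H](C)C(I)=C1
F6 | step 4 | 4-hydroxy-4-[(3R,6S)-6-methyl-3-(propan-2-yl)cyclohex-1-en-1-yl]-2-(2-methylprop-1-en-1-yl)-3-(propan-2-yloxy)cyclobut-2-en-1-one (both epimers at the ring carbon) | CC(C)[C@H]1CC[C@H](C)C(=C1)C1(O)C(OC(C)C)=C(C=C(C)C)C1=O
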